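## Structural features

The target is a trans-fused decalin carrying a quinone side chain. Ring A is C1–C2–C3–C4–C5–C10 with an exocyclic methylene on C4; ring B is C5–C6–C7–C8–C9–C10. C9 carries, through the methylene C11, a 2-hydroxy-5-methoxy-1,4-benzoquinone. Four contiguous stereocentres run C8 (H, CH3), C9 (CH3, C11), C10 (CH3, C1) and C5 (H). C9 and C10 are adjacent quaternary carbons, and the three methyl groups lie on one face of ring B. Because the C10 methyl is axial in the trans-decalin, the cis C8 methyl is axial as well. This 1,3-diaxial methyl pair means that a C4 ketone would be expected to prefer the cis ring fusion on equilibration, so C5–H has to be set kinetically and then kept away from enolising conditions. The fragile groups are the 1,1-disubstituted alkene (acid moves it or makes it cyclise onto the quinone oxygen) and the vinylogous acid/ester of the quinone (nucleophiles, redox). The real difficulty is the vicinal quaternary pair C9–C10 with defined relative configuration, flanked by C8 and C5. The feature exploited is that on C10 the ring A carbon C1 is cis to the C11 arm of C9. An oxygen on C11 can therefore hold a two-carbon acetal unit (C1–C2) and deliver C1 to C10 on that face by closing a temporary six-membered ring.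

## Logic of the disconnections

26 ⇒ 25. The O–H bond of the quinone hydroxyl is traced to an O–CH3 bond. This lets both quinone oxygen patterns come from an arene with four identical methoxy groups. The forward step must hydrolyse only the methoxy group flanked by the C11 chain, and under base, because the alkene does not tolerate acid.

25 ⇒ 24. The two C=O bonds are traced to aryl C–OCH3 bonds. The quinone is carried as a robust tetramethoxyarene through the organometallic and radical steps. The oxidant must spare the exocyclic alkene.

24 ⇒ 23 ⇒ 22 ⇒ 19 + 20. The C11–aryl bond is cut, together with the benzylic C–O bond that the coupling leaves behind. C11 is neopentyl, so displacement is excluded and carbonyl addition is the reliable bond construction. The gain is a decalin aldehyde plus a commercial arene. The demands are addition of a di-ortho-substituted aryllithium (21) to a hindered, non-enolisable aldehyde, and a radical deoxygenation that leaves the alkene alone.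

19 ⇒ 18 ⇒ 17. The oxidation level at C11 is adjusted and the C4=CH2 bond is cut. The methylene is put in directly after C5 is set, so the epimerisable C4 ketone exists in one intermediate only. The forward methylenation must be non-basic.

17 ⇒ 16 ⇒ 14. The C5–H and C6–H bonds (and C2–H, C3–H) are cut. C5 is then set by hydrogen delivery to a C5=C6 alkene and not inherited from earlier steps, so the C5 configuration of 12–14 need not be controlled. The demands are an α′-dehydrogenation of the enone and a face-selective hydrogenation.

14 ⇒ 12 (through 13). The C2=C3 bond is cut (aldol condensation). Ring A opens to a methyl ketone and a masked aldehyde that is already held in the tether. Only a six-membered aldol closure is possible.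

12 ⇒ 11. The C1–C10 bond is cut. This removes one quaternary centre and the temporary ring, and reduces the problem to a monocyclic enone with C8 and C9 in place. The forward step must add a tethered carbon radical to a fully substituted enone β-carbon, syn to C11.

11 ⇒ 9 + 10. The acetal C2–O(C11) bond and the C1–Br bond are cut. The tether comes from a vinyl ether and an electrophilic bromine source. The hindered primary alcohol must capture the oxocarbenium ion.

9 ⇒ 8 ⇒ 7. Oxidation levels at C11 and C4 are adjusted. C11 arrives as an ester, and the C4 ketone is recovered by selective allylic oxidation.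

7 ⇒ 6. The C5=C10 bond is cut (aldol cyclodehydration). Ring B opens to an acyclic 1,7-diketone. Only one six-membered closure exists, and it must be run without base to avoid retro-Claisen cleavage.

6 ⇒ 5 ⇒ 4 + 3. The C5–C6 bond is cut (olefination, then saturation). This adds C3–C5 as one stabilised ylide.

4 ⇒ 1 + 2. The C8–C9 bond is cut (conjugate addition). Both stereocentres arise from two commercial four- and seven-carbon pieces. The forward step must control C8 through the catalyst; C9 is the weaker point and is handled by separation at 7.

## Other disconnections considered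

Alternative 1: The cut removes the two carbons that become the C9 and C10 methyl groups and traces them to a cyclobutene. In the forward key step, irradiation of ring B enone A1 with acetylene A2 would give photoadduct A3.
- In favour: one step makes a bond to each quaternary carbon. The four-membered ring enforces the cis relationship. The usual preference of the excited enone for axial bond formation at the β-carbon puts the new ring anti to C5–H.
- Better than the chosen plan on one point: C5 is fixed beforehand and sits next to a ketal, so it cannot epimerise. The chosen plan must set C5 late (steps 9 and 10).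
- Against: A3 still lacks the C8 methyl. The cyclobutene must be cleaved and both carbons reduced to methyl groups at neopentyl positions. A1 needs its own enantioselective synthesis. Photochemistry with a gaseous alkyne is awkward to scale.
- Comparison: on structure the two plans are equal in using a temporary ring to enforce a cis relationship at C9–C10. On mechanism a triplet biradical cycloaddition and a radical conjugate addition both tolerate congestion. On step economy the alternative is clearly longer after the key step.

Alternative 2: The cut is through C7–C8 and C9–C10, opening ring B into diene A4 and dienophile A5. In the forward key step a chiral cationic boron Lewis acid would promote the endo cycloaddition to give aldehyde A6.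
- In favour: it is convergent. C8, C9 and C10 and the absolute configuration come in one step from achiral pieces. The E-dienophile and the endo rule give the all-cis methyl array with C11 cis to C1. C11 emerges as the aldehyde needed for aryl addition.
- Better than the chosen plan on two points: it would be markedly shorter, and C5 is not epimerisable because C4 is a ketal.
- Against: the bond C9–C10 joins a fully substituted diene terminus to a disubstituted dienophile carbon. The C10 methyl is the inward substituent of the diene, so the reactive s-cis conformer is strained. A bimolecular cycloaddition is very sensitive to this congestion. The diene and its ketal may not survive a strong cationic Lewis acid. C5–H still has to be set by hydrogenation of C5=C6.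
- Comparison: the chosen plan forms the same C–C bond type intramolecularly with an early-transition-state radical, which is mechanistically the safer way to make a vicinal quaternary pair, at the price of more steps.

Alternative 3: The cut is the C9–C10 bond, contracting ring B to a trans-hydrindane epoxy alcohol A7. In the forward key step a boron Lewis acid would open the epoxide at C9 and the C8–C10 bond would migrate to give ketone A8.
- In favour: a 1,2-shift of a fully substituted ring carbon onto a tertiary epoxide carbon is a dependable way to form adjacent quaternary centres. It is stereospecific (retention at C10, inversion at C9).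
- Better than the chosen plan on one point: the trans ring fusion is fixed in the hydrindane before the key step.
- Against: the configuration of C9 depends on the facial selectivity of epoxidising an exocyclic 1,1-disubstituted alkene next to a tertiary carbinol. Migration of C7 in place of C10, or fluorohydrin formation, can compete. The C8 methyl must still be introduced from the ketone. An enantiopure trans-hydrindane with the ring A oxygen at C4 is itself a multi-step target.
- Comparison: the two plans are equal in making the C9–C10 relationship by an intramolecular, stereochemically defined event. The alternative is longer overall and rests on an acyclic stereocentre that the chosen plan avoids.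

Key step: step 7

Remark on the chemistry: centres that are destroyed later are drawn as one epimer or left unspecified, and both epimers are assumed to react alike. These are the acetal carbon of 11–13, the carbinol carbons of 8, 22 and 23, and C5 of 12–14.

Step 1
Reactants: 1 ethyl 2-methyl-3-oxobutanoate; 2 (E)-but-2-enal; 3 1-(triphenyl-λ5-phosphanylidene)propan-2-one
Product: 5 ethyl (2R,3S,5E)-2-acetyl-2,3-dimethyl-7-oxooct-5-enoate, via aldehyde 4 (not isolated)
Conditions: (R)-2-[diphenyl(trimethylsilyloxy)methyl]pyrrolidine (10 mol%), PhCO2H (10 mol%), toluene, 0 °C to rt; then 3, rt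
Reagents that add atoms: none
Why: Iminium-catalysed Michael addition, in which the aryl(silyloxy)methyl group of the (R)-amine blocks one face of the E-iminium ion so that C8 is formed S under catalyst control, whereas the face of the nucleophile (C9) is not firmly controlled and the 2S epimer is carried on to step 3; the aldehyde is trapped in the same flask by Wittig olefination with the stabilised ylide, which should give the E-enone and prevent retro-Michael loss.

Step 2
Reactants: 5 ethyl (2R,3S,5E)-2-acetyl-2,3-dimethyl-7-oxooct-5-enoate
Product: 6 ethyl (2R,3S)-2-acetyl-2,3-dimethyl-7-oxooctanoate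
Conditions: H2 (1 atm), 10% Pd/C, EtOAc, rt
Reagents that add atoms: none
Why: Heterogeneous hydrogenation of the disubstituted enone C=C; the ketones and the ester are inert under these conditions and no stereocentre is touched.

Step 3
Reactants: 6 ethyl (2R,3S)-2-acetyl-2,3-dimethyl-7-oxooctanoate
Product: 7 ethyl (1R,6S)-3-acetyl-1,2,6-trimethylcyclohex-2-ene-1-carboxylate
Conditions: TsOH·H2O (10 mol%), toluene, reflux, water separator; chromatography
Reagents that add atoms: none
Why: Intramolecular aldol addition and dehydration, in which only the C5 enol of the chain ketone can reach the C10 carbonyl through a six-membered ring (every other pairing would need an eight-membered ring) and acid avoids retro-Claisen cleavage of the α,α-disubstituted β-keto ester. C8 and C9 are untouched, and the rigid ring should allow the (1S,6S) diastereomer from step 1 to be removed by chromatography.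

Step 4
Reactants: 7 ethyl (1R,6S)-3-acetyl-1,2,6-trimethylcyclohex-2-ene-1-carboxylate
Product: 8 1-[(3R,4S)-3-(hydroxymethyl)-2,3,4-trimethylcyclohex-1-en-1-yl]ethan-1-ol (both carbinol epimers)
Conditions: i-Bu2AlH (5 equiv), CH2Cl2, −78 °C to 0 °C; aqueous work-up
Reagents that add atoms: none
Why: Hydride reduction of the ester to the primary alcohol (C11) together with 1,2-reduction of the enone carbonyl; the new carbinol centre is uncontrolled and is removed in step 5.

Step 5
Reactants: 8 1-[(3R,4S)-3-(hydroxymethyl)-2,3,4-trimethylcyclohex-1-en-1-yl]ethan-1-ol
Product: 9 1-[(3R,4S)-3-(hydroxymethyl)-2,3,4-trimethylcyclohex-1-en-1-yl]ethan-1-one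
Conditions: MnO2 (excess), CH2Cl2, rt
Reagents that add atoms: none
Why: Selective allylic oxidation, since MnO2 oxidises the allylic secondary alcohol back to the enone and leaves the saturated neopentyl primary alcohol alone.

Step 6
Reactants: 9 1-[(3R,4S)-3-(hydroxymethyl)-2,3,4-trimethylcyclohex-1-en-1-yl]ethan-1-one; 10 ethoxyethene
Product: 11 1-[(3R,4S)-3-{[(1R)-2-bromo-1-ethoxyethoxy]methyl}-2,3,4-trimethylcyclohex-1-en-1-yl]ethan-1-one (one acetal epimer drawn; both are formed and used)
Conditions: N-bromosuccinimide, CH2Cl2, −40 °C to 0 °C
Reagents that add atoms: N-bromosuccinimide, O=C1CCC(=O)N1Br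
Why: Haloacetalisation, in which electrophilic bromine adds to the electron-rich vinyl ether and the primary alcohol captures the oxocarbenium ion; the hindered, electron-poor enone alkene should not compete.

Step 7
Reactants: 11 1-[(3R,4S)-3-{[(1R)-2-bromo-1-ethoxyethoxy]methyl}-2,3,4-trimethylcyclohex-1-en-1-yl]ethan-1-one
Product: 12 1-(3-ethoxy-4a,8,8a-trimethyloctahydro-1H-isochromen-5-yl)ethan-1-one, cis-fused, C1 and C11 on the same face (configuration as in its SMILES)
Conditions: Bu3SnH (1.3 equiv, syringe pump), AIBN (0.2 equiv), benzene (0.01 M), 80 °C
Reagents that add atoms: none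
Why: The tributyltin radical abstracts bromine from 11 to give a nucleophilic primary radical at C1. Held by the acetal on the C11 oxygen, this radical adds to the electrophilic β-carbon C10 of the enone through a chair-like six-membered transition state (6-exo-trig), forming C1–C10 and the tetrahydropyran ring, and the α-acyl radical at C5 then takes hydrogen from Bu3SnH and carries the chain. The closest known reaction type is the haloacetal (Ueno–Stork) radical cyclisation onto an enone β-carbon. C10 is controlled by the tether: the three-atom link C9–C11–O reaches only the face of C10 syn to C11, so C1 ends cis to C11 and the new bicycle is cis-fused, with C8 and C9 as spectators. C5 is set by hydrogen-atom transfer and is drawn with H anti to the C10 methyl, but it is not relied upon because steps 9 and 10 erase and re-set it. The step needs attack at C10 and not 7-endo attack at C5, which polarity matching and ring size secure. It also needs ring closure to outrun direct reduction of the radical, which high dilution and slow stannane addition secure; (Me3Si)3SiH is the slower hydrogen donor to use if reduction still competes. The acetal carbon (C2, aldehyde level) is a mixture and is destroyed in step 8.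

Step 8
Reactants: 12 1-(3-ethoxy-4a,8,8a-trimethyloctahydro-1H-isochromen-5-yl)ethan-1-one
Product: 14 5-(hydroxymethyl)-4a,5,6-trimethyl-4a,5,6,7,8,8a-hexahydronaphthalen-1(4H)-one (ring A enone; C5 as carried from 12), via lactol 13 (not isolated)
Conditions: 1 M HCl, THF, rt; then KOH, MeOH, 50 °C
Reagents that add atoms: none
Why: Acetal hydrolysis frees the C2 aldehyde (as its lactol) and the C11 hydroxyl, and base then effects the intramolecular aldol condensation of the acetyl methyl (C3) onto C2, the only closure that gives a six-membered ring. Any epimerisation at C5 under the base is harmless because step 9 removes that centre.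

Step 9
Reactants: 14 5-(hydroxymethyl)-4a,5,6-trimethyl-4a,5,6,7,8,8a-hexahydronaphthalen-1(4H)-one
Product: 16 5-(hydroxymethyl)-4a,5,6-trimethyl-4a,5,6,7-tetrahydronaphthalen-1(4H)-one (cross-conjugated dienone, C2=C3 and C5=C6), via silyl dienol ether 15 (not isolated)
Conditions: LiN(i-Pr)2 (3 equiv), Me3SiCl, THF, −78 °C; then Pd(OAc)2 (1.1 equiv), MeCN, rt; dilute aqueous citric acid work-up
Reagents that add atoms: none
Why: Saegusa–Ito dehydrogenation, in which kinetic α′-deprotonation at C5 (the only α′ position) gives the cross-conjugated silyl dienol ether and the hydroxyl is silylated in passing, then palladation and β-hydride elimination toward C6 give the dienone and the silyl ether falls off on work-up. Both C5 epimers of 14 converge on 16.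

Step 10
Reactants: 16 5-(hydroxymethyl)-4a,5,6-trimethyl-4a,5,6,7-tetrahydronaphthalen-1(4H)-one
Product: 17 5-(hydroxymethyl)-4a,5,6-trimethyloctahydronaphthalen-1(2H)-one, trans-fused (C5–H anti to the C10 methyl)
Conditions: H2 (1–3 atm), 10% Pd/C, EtOAc, rt; filtered and used at once
Reagents that add atoms: none
Why: Heterogeneous hydrogenation of both C=C bonds, in which the face of C5=C6 that carries the methyl groups is blocked by the pseudo-axial C10 methyl on the allylic carbon and by the C8 methyl, while the opposite face carries only the C11 hydroxymethyl group, which can also anchor the substrate to the metal. Syn delivery from that face should put C5–H cis to C11 and anti to the C10 methyl (trans fusion), as in the hydrogenation of Δ5-olefins next to an angular methyl group; neutral conditions avoid enolisation of the product.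

Step 11
Reactants: 17 5-(hydroxymethyl)-4a,5,6-trimethyloctahydronaphthalen-1(2H)-one
Product: 18 [(1R,2S,4aS,8aS)-1,2,8a-trimethyl-5-methylidenedecahydronaphthalen-1-yl]methanol
Conditions: Zn, CH2Br2, TiCl4, THF/CH2Cl2, 0 °C to rt (excess reagent)
Reagents that add atoms: dibromomethane, BrCBr
Why: Zn/CH2Br2/TiCl4 (Takai–Lombardo) methylenation, whose non-basic gem-dimetallic reagent methylenates hindered, epimerisable ketones without enolisation and tolerates the free hydroxyl as its titanium alkoxide. C5 is therefore retained and is no longer epimerisable afterwards.

Step 12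
Reactants: 18 [(1R,2S,4aS,8aS)-1,2,8a-trimethyl-5-methylidenedecahydronaphthalen-1-yl]methanol
Product: 19 (1R,2S,4aS,8aS)-1,2,8a-trimethyl-5-methylidenedecahydronaphthalene-1-carbaldehyde
Conditions: triacetoxyperiodinane (DMP), CH2Cl2, rt
Reagents that add atoms: none
Why: Hypervalent-iodine oxidation of the neopentyl primary alcohol to an aldehyde that cannot enolise (C9 is quaternary); the isolated alkene is inert.

Step 13
Reactants: 19 (1R,2S,4aS,8aS)-1,2,8a-trimethyl-5-methylidenedecahydronaphthalene-1-carbaldehyde; 20 1,2,4,5-tetramethoxybenzene
Product: 22 [(1R,2S,4aS,8aS)-1,2,8a-trimethyl-5-methylidenedecahydronaphthalen-1-yl](2,3,5,6-tetramethoxyphenyl)methanol (both carbinol epimers), via aryllithium 21 (not isolated)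
Conditions: 20 (2 equiv), n-BuLi (1.9 equiv), THF, 0 °C to rt; then 19, −78 °C to 0 °C; H2O
Reagents that add atoms: none
Why: Directed ortho-lithiation between two methoxy groups, then 1,2-addition of the aryllithium to the aldehyde, which has no α-hydrogen and so cannot be lost to enolisation; the carbinol centre is removed in step 15.

Step 14
Reactants: 22 [(1R,2S,4aS,8aS)-1,2,8a-trimethyl-5-methylidenedecahydronaphthalen-1-yl](2,3,5,6-tetramethoxyphenyl)methanol
Product: 23 O-{[(1R,2S,4aS,8aS)-1,2,8a-trimethyl-5-methylidenedecahydronaphthalen-1-yl](2,3,5,6-tetramethoxyphenyl)methyl} S-methyl carbonodithioate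
Conditions: NaH, CS2, then MeI, THF, 0 °C to rt
Reagents that add atoms: carbon disulfide, S=C=S; iodomethane, CI
Why: Xanthate formation from the alkoxide; with no β-hydrogen on C9, thermal syn-elimination of the xanthate is not possible.

Step 15
Reactants: 23 O-{[(1R,2S,4aS,8aS)-1,2,8a-trimethyl-5-methylidenedecahydronaphthalen-1-yl](2,3,5,6-tetramethoxyphenyl)methyl} S-methyl carbonodithioate
Product: 24 1,2,4,5-tetramethoxy-3-{[(1R,2S,4aS,8aS)-1,2,8a-trimethyl-5-methylidenedecahydronaphthalen-1-yl]methyl}benzene
Conditions: Bu3SnH, AIBN, toluene, 100 °C
Reagents that add atoms: none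
Why: Barton–McCombie deoxygenation through a stabilised benzylic radical that is reduced by the stannane; the neutral radical conditions spare the acid-sensitive alkene, and the radical cannot close onto it because C4 is equatorial on ring B.

Step 16
Reactants: 24 1,2,4,5-tetramethoxy-3-{[(1R,2S,4aS,8aS)-1,2,8a-trimethyl-5-methylidenedecahydronaphthalen-1-yl]methyl}benzene
Product: 25 2,5-dimethoxy-3-{[(1R,2S,4aS,8aS)-1,2,8a-trimethyl-5-methylidenedecahydronaphthalen-1-yl]methyl}cyclohexa-2,5-diene-1,4-dione
Conditions: (NH4)2Ce(NO3)6, MeCN/H2O, 0 °C
Reagents that add atoms: water, O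
Why: Oxidative demethylation of the electron-rich arene by tetravalent cerium, in which water attacks the arene radical cation at a para pair of methoxy-bearing carbons and methanol is lost. The isolated alkene is much harder to oxidise, and oxidation across an adjacent methoxy pair would not be a loss because the hydrolysis and tautomerisation of step 17 lead to the same hydroxyquinone.

Step 17
Reactants: 25 2,5-dimethoxy-3-{[(1R,2S,4aS,8aS)-1,2,8a-trimethyl-5-methylidenedecahydronaphthalen-1-yl]methyl}cyclohexa-2,5-diene-1,4-dione
Product: 26 2-hydroxy-5-methoxy-3-{[(1R,2S,4aS,8aS)-1,2,8a-trimethyl-5-methylidenedecahydronaphthalen-1-yl]methyl}cyclohexa-2,5-diene-1,4-dione (CNP0109104.1)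
Conditions: KOH, MeOH/H2O, 60 °C; then cold dilute HCl to pH 3
Reagents that add atoms: potassium hydroxide, [K+].[OH-]
Why: Addition–elimination hydrolysis of a vinylogous ester, in which the methoxy group flanked by the alkyl chain is twisted out of conjugation and is the more reactive one, as known for 3-alkyl-2,5-dimethoxybenzoquinones, and the product is protected from a second hydrolysis as its anion. Base is used because acid would move the exocyclic alkene.

Compound list

1 | ethyl 2-methyl-3-oxobutanoate | CCOC(=O)C(C)C(C)=O | starting material
2 | (E)-but-2-enal | C/C=C/C=O | starting material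
3 | 1-(triphenyl-λ5-phosphanylidene)propan-2-one | CC(=O)C=P(c1ccccc1)(c1ccccc1)c1ccccc1 | starting material
4 | ethyl (2R,3S)-2-acetyl-2,3-dimethyl-5-oxopentanoate (not isolated) | CCOC(=O)[C@@](C)(C(C)=O)[C@@H](C)CC=O | intermediate
5 | ethyl (2R,3S,5E)-2-acetyl-2,3-dimethyl-7-oxooct-5-enoate | CCOC(=O)[C@@](C)(C(C)=O)[C@@H](C)C/C=C/C(C)=O | intermediate
6 | ethyl (2R,3S)-2-acetyl-2,3-dimethyl-7-oxooctanoate | CCOC(=O)[C@@](C)(C(C)=O)[C@@H](C)CCCC(C)=O | intermediate
7 | ethyl (1R,6S)-3-acetyl-1,2,6-trimethylcyclohex-2-ene-1-carboxylate | CC(=O)C1=C(C)[C@](C)(C(=O)OCC)[C@@H](C)CC1 | intermediate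
8 | 1-[(3R,4S)-3-(hydroxymethyl)-2,3,4-trimethylcyclohex-1-en-1-yl]ethan-1-ol (carbinol epimers) | CC(O)C1=C(C)[C@](C)(CO)[C@@H](C)CC1 | intermediate
9 | 1-[(3R,4S)-3-(hydroxymethyl)-2,3,4-trimethylcyclohex-1-en-1-yl]ethan-1-one | CC(=O)C1=C(C)[C@](C)(CO)[C@@H](C)CC1 | intermediate
10 | ethoxyethene | C=COCC | starting material
11 | 1-[(3R,4S)-3-{[(1R)-2-bromo-1-ethoxyethoxy]methyl}-2,3,4-trimethylcyclohex-1-en-1-yl]ethan-1-one (one acetal epimer drawn) | CC(=O)C1=C(C)[C@](C)(CO[C@@H](OCC)CBr)[C@@H](C)CC1 | intermediate
12 | 1-(3-ethoxy-4a,8,8a-trimethyloctahydro-1H-isochromen-5-yl)ethan-1-one, cis-fused (C5 as drawn, C5 epimer tolerated) | CC(=O)[C@@H]1CC[C@H](C)[C@@]2(C)CO[C@@H](OCC)C[C@@]12C | intermediate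
13 | 1-(3-hydroxy-4a,8,8a-trimethyloctahydro-1H-isochromen-5-yl)ethan-1-one, lactol (not isolated) | CC(=O)[C@@H]1CC[C@H](C)[C@@]2(C)COC(O)C[C@@]12C | intermediate
14 | 5-(hydroxymethyl)-4a,5,6-trimethyl-4a,5,6,7,8,8a-hexahydronaphthalen-1(4H)-one (C5 as carried from 12) | O=C1C=CC[C@@]2(C)[C@H]1CC[C@H](C)[C@@]2(C)CO | intermediate
15 | bis(trimethylsilyl) dienol ether of 14: C4–OSiMe3 on C4=C5, C11–OSiMe3 (not isolated) | C[Si](C)(C)OC1=C2CC[C@H](C)[C@@](C)(CO[Si](C)(C)C)[C@@]2(C)CC=C1 | intermediate
16 | 5-(hydroxymethyl)-4a,5,6-trimethyl-4a,5,6,7-tetrahydronaphthalen-1(4H)-one | O=C1C=CC[C@@]2(C)C1=CC[C@H](C)[C@@]2(C)CO | intermediate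
17 | 5-(hydroxymethyl)-4a,5,6-trimethyloctahydronaphthalen-1(2H)-one, trans-fused | O=C1CCC[C@@]2(C)[C@H]1CC[C@H](C)[C@@]2(C)CO | intermediate
18 | [(1R,2S,4aS,8aS)-1,2,8a-trimethyl-5-methylidenedecahydronaphthalen-1-yl]methanol | C=C1CCC[C@@]2(C)[C@H]1CC[C@H](C)[C@@]2(C)CO | intermediate
19 | (1R,2S,4aS,8aS)-1,2,8a-trimethyl-5-methylidenedecahydronaphthalene-1-carbaldehyde | C=C1CCC[C@@]2(C)[C@H]1CC[C@H](C)[C@@]2(C)C=O | intermediate
20 | 1,2,4,5-tetramethoxybenzene | COc1cc(OC)c(OC)cc1OC | starting material
21 | (2,3,5,6-tetramethoxyphenyl)lithium (not isolated) | [Li]c1c(OC)c(OC)cc(OC)c1OC | intermediate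
22 | [(1R,2S,4aS,8aS)-1,2,8a-trimethyl-5-methylidenedecahydronaphthalen-1-yl](2,3,5,6-tetramethoxyphenyl)methanol (carbinol epimers) | C=C1CCC[C@@]2(C)[C@H]1CC[C@H](C)[C@@]2(C)C(O)c1c(OC)c(OC)cc(OC)c1OC | intermediate
23 | O-{[(1R,2S,4aS,8aS)-1,2,8a-trimethyl-5-methylidenedecahydronaphthalen-1-yl](2,3,5,6-tetramethoxyphenyl)methyl} S-methyl carbonodithioate | C=C1CCC[C@@]2(C)[C@H]1CC[C@H](C)[C@@]2(C)C(OC(=S)SC)c1c(OC)c(OC)cc(OC)c1OC | intermediate
24 | 1,2,4,5-tetramethoxy-3-{[(1R,2S,4aS,8aS)-1,2,8a-trimethyl-5-methylidenedecahydronaphthalen-1-yl]methyl}benzene | C=C1CCC[C@@]2(C)[C@H]1CC[C@H](C)[C@@]2(C)Cc1c(OC)c(OC)cc(OC)c1OC | intermediate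
25 | 2,5-dimethoxy-3-{[(1R,2S,4aS,8aS)-1,2,8a-trimethyl-5-methylidenedecahydronaphthalen-1-yl]methyl}cyclohexa-2,5-diene-1,4-dione | C=C1CCC[C@@]2(C)[C@H]1CC[C@H](C)[C@@]2(C)CC1=C(OC)C(=O)C=C(OC)C1=O | intermediate
26 | 2-hydroxy-5-methoxy-3-{[(1R,2S,4aS,8aS)-1,2,8a-trimethyl-5-methylidenedecahydronaphthalen-1-yl]methyl}cyclohexa-2,5-diene-1,4-dione | C=C1CCC[C@@]2(C)[C@H]1CC[C@H](C)[C@@]2(C)CC1=C(O)C(=O)C=C(OC)C1=O | target

Total step count: 17. Longest linear sequence: 17 steps (1 and 2 to 26); the arene 20 enters at step 13.

Least certain steps

Step 7 (key step). The most likely failure is hydrogen transfer to the primary radical before it closes. The β-carbon C10 is fully substituted and flanked by quaternary C9, and the acetyl group of a 1-acetyl-2-methylcyclohexene is twisted out of conjugation, so the enone is a weaker radical acceptor than usual. The fallback keeps the C11-oxygen tether but changes the mechanism from radical to polar. It sets out from 9 and comes back at 14.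
- Transfer vinylation of 9 with 10 (Pd(OCOCF3)2, 4,7-diphenyl-1,10-phenanthroline) would give the vinyl ether 1-[(3R,4S)-3-[(ethenyloxy)methyl]-2,3,4-trimethylcyclohex-1-en-1-yl]ethan-1-one F1.
- Me2AlCl at −78 °C would activate the ketone, so that the enol ether terminus (C1) attacks C10 on the C11 face and the enolate oxygen closes onto the oxocarbenium carbon C2. This is a formal intramolecular inverse-demand hetero-Diels–Alder reaction and would give the bridged enol-ether acetal F2.
- The conditions of step 8 would hydrolyse F2 through lactol 13 to 14.

Step 1. The likely failure is poor facial selectivity at the nucleophile, so that C9 forms as a near-even mixture while only C8 is catalyst-controlled. Sluggish addition of the α-substituted keto ester is a second concern. The fallback replaces conjugate addition by allylic substitution. It sets out from 1 and comes back at 4, which then meets 3 as in step 1.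
- The lithium enolate of 1 (LiOt-Bu) and (E)-but-2-enyl methyl carbonate, under [Ir(cod)Cl]2 and a chiral phosphoramidite, would give the branched product ethyl (2R,3S)-2-acetyl-2,3-dimethylpent-4-enoate F3. This reaction class builds vicinal quaternary and tertiary centres from acyclic β-keto esters with both centres formed at one catalyst-bound allyl. The ligand enantiomer would be chosen for 3S, and the sense at C2 would have to be confirmed.
- Hydroboration with 9-borabicyclo[3.3.1]nonane and oxidation with NaBO3 would give ethyl (2R,3S)-2-acetyl-5-hydroxy-2,3-dimethylpentanoate F4.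
- Triacetoxyperiodinane would oxidise F4 to 4.

Step 9. The likely failure is deprotonation at the γ-carbon C1 in place of the hindered α′-methine C5, or reluctant β-hydride elimination from a congested palladium enolate. The fallback removes the C5 and C6 hydrogens without a lithium enolate. It sets out from 14 and comes back at 16.
- Silylation (t-BuMe2SiCl, imidazole) would give the tert-butyldimethylsilyl ether of 14 F5.
- 2-Iodoxybenzoic acid in DMSO at 75 °C dehydrogenates enones at the α′,β′-positions through the enol and single-electron oxidation, and would give the tert-butyldimethylsilyl ether of 16 F6.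
- Bu4NF would release 16.

Step 10. The likely failure is poor facial selectivity in hydrogen delivery to C5, which would give the cis-fused ketone, the isomer that equilibration would also favour. The fallback changes the control element from steric approach on a metal surface to substrate-directed delivery. It sets out from 16 and comes back at 17 with no new compound: [Ir(cod)(PCy3)(py)]PF6 with H2 in CH2Cl2 binds the C11 hydroxyl and should deliver hydrogen to C5=C6 from the C11 face while also saturating C2=C3.

Step 17. The likely failure is loss of regioselectivity between the two methoxy groups, or hydrolysis of both. The fallback hydrolyses fully and then differentiates the two hydroxyls. It sets out from 25 and comes back at 26.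
- Prolonged KOH treatment would give 2,5-dihydroxy-3-{[(1R,2S,4aS,8aS)-1,2,8a-trimethyl-5-methylidenedecahydronaphthalen-1-yl]methyl}cyclohexa-2,5-diene-1,4-dione F7.
- One equivalent of Me3SiCHN2 in MeOH/toluene would methylate the less hindered hydroxyl, the one next to the ring C–H and not the one flanked by the alkyl chain, giving 26 without acid.

Further compounds

F1 | step 7 | 1-[(3R,4S)-3-[(ethenyloxy)methyl]-2,3,4-trimethylcyclohex-1-en-1-yl]ethan-1-one | CC(=O)C1=C(C)[C@](C)(COC=C)[C@@H](C)CC1
F2 | step 7 | bridged enol-ether acetal (C2 bonded to the C11 oxygen and to the C4 enol oxygen, C4=C5, C1–C10 formed) | CC1=C2CC[C@H](C)[C@@]3(C)CO[C@@H](O1)C[C@@]23C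
F3 | step 1 | ethyl (2R,3S)-2-acetyl-2,3-dimethylpent-4-enoate | CCOC(=O)[C@@](C)(C(C)=O)[C@@H](C)C=C
F4 | step 1 | ethyl (2R,3S)-2-acetyl-5-hydroxy-2,3-dimethylpentanoate | CCOC(=O)[C@@](C)(C(C)=O)[C@@H](C)CCO
F5 | step 9 | tert-butyldimethylsilyl ether of 14 | O=C1C=CC[C@@]2(C)[C@H]1CC[C@H](C)[C@@]2(C)CO[Si](C)(C)C(C)(C)C
F6 | step 9 | tert-butyldimethylsilyl ether of 16 | O=C1C=CC[C@@]2(C)C1=CC[C@H](C)[C@@]2(C)CO[Si](C)(C)C(C)(C)C
F0 | step 10 | none | none
F7 | step 17 | 2,5-dihydroxy-3-{[(1R,2S,4aS,8aS)-1,2,8a-trimethyl-5-methylidenedecahydronaphthalen-1-yl]methyl}cyclohexa-2,5-diene-1,4-dione | C=C1CCC[C@@]2(C)[C@H]1CC[C@H](C)[C@@]2(C)CC1=C(O)C(=O)C=C(O)C1=O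
A1 | alternative 1 | ring B enone: C8 ketone, C9=C10, C9–CH2OSi(t-Bu)Me2, C4 dioxolane, C5–H as in the target | C12(OCCO1)CCCC3=C(CO[Si](C)(C)C(C)(C)C)C(=O)CC[C@@H]23
A2 | alternative 1 | acetylene | C#C
A3 | alternative 1 | cyclobutene photoadduct fused across C9–C10 anti to C5–H (C8 ketone, C4 dioxolane) | C12(OCCO1)CCC[C@@]3(C=C4)[C@H]2CCC(=O)[C@@]34CO[Si](C)(C)C(C)(C)C
A4 | alternative 2 | 6-ethenyl-7-methyl-1,4-dioxaspiro[4.5]dec-6-ene | C=CC1=C(C)CCCC12OCCO2
A5 | alternative 2 | (E)-2-methylbut-2-enal | C/C=C(\C)C=O
A6 | alternative 2 | ring B cyclohexene (C5=C6) C11 aldehyde with C8, C9, C10 set, C4 dioxolane | C12(OCCO1)CCC[C@@]3(C)C2=CC[C@H](C)[C@@]3(C)C=O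
A7 | alternative 3 | 7a-methyl trans-hydrindane with tertiary C8 carbinol bearing a 2-methyloxiran-2-yl group, C4 dioxolane | C12(OCCO1)CCC[C@@]3(C)[C@H]2CC[C@@]3(O)[C@]4(C)CO4
A8 | alternative 3 | trans-decalin C8 ketone with C9 methyl and C11 hydroxymethyl, C4 dioxolane | C12(OCCO1)CCC[C@@]3(C)[C@H]2CCC(=O)[C@@]3(C)CO
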